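**Retrosynthetic overview**
- The amide bond is made last, from the free sphingoid aminotriol and (2R)-2-hydroxypentacosanoic acid; the acid comes from methyl (R)-glycidate and a C22 Grignard reagent.
- Key disconnection C2–C3 of the sphingoid base: SmI2-mediated reductive cross-coupling of a glycolaldehyde-derived (R)-tert-butanesulfinyl imine with an α-silyloxy aldehyde. Two carbons that are both electrophilic are joined through a nucleophilic ketyl; C2 and C3 are set in this step.
- The aldehyde (C3–C17) comes from cross-metathesis (C6=C7) of a cyclopropyl-hexene with a pentenoate made from methyl (R)-glycidate and vinyl Grignard (C4 stereocentre from the glycidate).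
- The only ring, the trans-cyclopropane, is formed first by Charette cyclopropanation of (E)-hept-2-en-1-ol and extended by a copper-catalysed Grignard coupling.

Assumption: the acyl chain is read as 23 carbons before the carbinol carbon, i.e. (2R)-2-hydroxypentacosanoyl; vinylmagnesium bromide, SmI2 (0.1 M in THF) and the Charette dioxaborolane ligand are bought.

**Route**

Step 1
Reactants: 1 (2E)-hept-2-en-1-ol
Product: 2 [(1S,2S)-2-butylcyclopropyl]methanol
Conditions: Et2Zn, CH2I2, DME, (4R,5R)-2-butyl-N,N,N′,N′-tetramethyl-1,3,2-dioxaborolane-4,5-dicarboxamide (1.2 equiv), CH2Cl2, −10 °C to rt; aq. NH4Cl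
Reagents that add atoms: diiodomethane, ICI
Why: Charette asymmetric Simmons–Smith cyclopropanation, in which the zinc alkoxide of the allylic alcohol binds the (4R,5R)-dioxaborolane and Zn(CH2I)2 is delivered to one alkene face; stereospecific syn addition turns the E-alkene into the trans ring and sets both ring centres as (1S,2S), the same facial sense as for cinnamyl alcohol.

Step 2
Reactants: 2 [(1S,2S)-2-butylcyclopropyl]methanol
Product: 3 (1S,2S)-1-(bromomethyl)-2-butylcyclopropane
Conditions: CBr4, PPh3, CH2Cl2, −20 to 0 °C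
Reagents that add atoms: carbon tetrabromide, BrC(Br)(Br)Br
Why: Appel bromination, an SN2 displacement of the alkoxyphosphonium at the primary carbon run cold so that no cyclopropylcarbinyl cation (ring opening) forms; the ring stereocentres are not touched.

Step 3
Reactants: 3 (1S,2S)-1-(bromomethyl)-2-butylcyclopropane, 4 5-bromopent-1-ene
Product: 6 (1S,2S)-1-butyl-2-(hex-5-en-1-yl)cyclopropane, via pent-4-en-1-ylmagnesium bromide 5 (not isolated)
Conditions: 4, Mg, THF; then 3, Li2CuCl4 (3 mol%), THF, −20 °C to rt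
Reagents that add atoms: none
Why: Copper-catalysed sp3–sp3 Grignard cross-coupling (Kochi type), which proceeds by SN2-like attack on the primary bromide and not through a free cyclopropylcarbinyl radical, so the ring stays closed and no stereocentre is involved.

Step 4
Reactants: 7 methyl (2R)-oxirane-2-carboxylate (methyl (R)-glycidate), 8 vinylmagnesium bromide
Product: 9 methyl (2R)-2-hydroxypent-4-enoate
Conditions: CuI (10 mol%), THF, −78 to −40 °C; aq. NH4Cl
Reagents that add atoms: none
Why: Copper-catalysed epoxide opening by the Grignard reagent at the unsubstituted C3, faster than ester addition at low temperature; C2 is not a reacting centre and stays R.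

Step 5
Reactants: 9 methyl (2R)-2-hydroxypent-4-enoate
Product: 10 methyl (2R)-2-[(tert-butyldimethylsilyl)oxy]pent-4-enoate
Conditions: TBSCl, imidazole, DMF, rt
Reagents that add atoms: tert-butyldimethylsilyl chloride, CC(C)(C)[Si](C)(C)Cl
Why: Standard silyl ether formation; the bulky, non-chelating silyl ether is wanted for the facial control in step 9 and falls off with acid in step 10.

Step 6
Reactants: 6 (1S,2S)-1-butyl-2-(hex-5-en-1-yl)cyclopropane, 10 methyl (2R)-2-[(tert-butyldimethylsilyl)oxy]pent-4-enoate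
Product: 11 methyl (2R,4E)-9-[(1S,2S)-2-butylcyclopropyl]-2-[(tert-butyldimethylsilyl)oxy]non-4-enoate
Conditions: second-generation Hoveyda–Grubbs catalyst (5 mol%), 10 (3 equiv), CH2Cl2, 40 °C; then chromatography on AgNO3-impregnated SiO2
Reagents that add atoms: none
Why: Olefin cross-metathesis of two terminal alkenes with the cheap partner in excess; secondary metathesis gives the thermodynamic mixture (expected E:Z about 5:1), the minor Z isomer is removed by argentation chromatography, and no stereocentre is touched.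

Step 7
Reactants: 11 methyl (2R,4E)-9-[(1S,2S)-2-butylcyclopropyl]-2-[(tert-butyldimethylsilyl)oxy]non-4-enoate
Product: 12 (2R,4E)-9-[(1S,2S)-2-butylcyclopropyl]-2-[(tert-butyldimethylsilyl)oxy]non-4-enal
Conditions: i-Bu2AlH (1.05 equiv), CH2Cl2, −78 °C; aq. potassium sodium tartrate; used crude
Reagents that add atoms: none
Why: Partial hydride reduction of an ester, in which the α-silyloxy aluminium hemiacetal is stable at −78 °C and releases the aldehyde only on work-up; cold, non-basic conditions leave the α-centre R.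

Step 8
Reactants: 13 [(tert-butyldimethylsilyl)oxy]acetaldehyde, 14 (R)-2-methylpropane-2-sulfinamide
Product: 15 (R)-N-[(E)-2-[(tert-butyldimethylsilyl)oxy]ethylidene]-2-methylpropane-2-sulfinamide
Conditions: CuSO4 (anhydrous), CH2Cl2, rt
Reagents that add atoms: none
Why: Ellman condensation of an aldehyde with tert-butanesulfinamide, CuSO4 acting as Lewis acid and water scavenger; the E-imine forms and the sulfur stereocentre is retained.

Step 9
Reactants: 12 (2R,4E)-9-[(1S,2S)-2-butylcyclopropyl]-2-[(tert-butyldimethylsilyl)oxy]non-4-enal, 15 (R)-N-[(E)-2-[(tert-butyldimethylsilyl)oxy]ethylidene]-2-methylpropane-2-sulfinamide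
Product: 17 (R)-N-[(2S,3S,4R,6E)-11-[(1S,2S)-2-butylcyclopropyl]-1,4-bis[(tert-butyldimethylsilyl)oxy]-3-hydroxyundec-6-en-2-yl]-2-methylpropane-2-sulfinamide, via samarium ketyl radical 16 (not isolated)
Conditions: SmI2 (2.5 equiv), t-BuOH (2.5 equiv), 15 (2 equiv), THF, −78 °C
Reagents that add atoms: none
Why: SmI2-mediated reductive aza-pinacol cross-coupling, in which one-electron reduction turns the aldehyde carbon of 12 into the nucleophilic ketyl 16 that adds to the imine carbon of 15, and a second electron plus t-BuOH give the sulfinamide; the tert-butanesulfinyl group blocks one imine face in its s-cis conformer (C2 formed S), the open approach gives the anti 2-amino-3-ol, and the dipole-minimised Felkin-type arrangement of the non-chelating α-silyloxy ketyl puts the new C3–OH anti to C4–OTBS, so reagent and substrate control both point to (2S,3S,4R).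

Step 10
Reactants: 17 (R)-N-[(2S,3S,4R,6E)-11-[(1S,2S)-2-butylcyclopropyl]-1,4-bis[(tert-butyldimethylsilyl)oxy]-3-hydroxyundec-6-en-2-yl]-2-methylpropane-2-sulfinamide
Product: 18 (2S,3S,4R,6E)-2-amino-11-[(1S,2S)-2-butylcyclopropyl]undec-6-ene-1,3,4-triol
Conditions: HCl (3 M in MeOH), rt; then aq. NaOH, extraction
Reagents that add atoms: none
Why: Acidic methanolysis cleaves the N–S bond of the sulfinamide and both silyl ethers in one operation; the isolated alkene and the alkyl cyclopropane are inert to HCl/MeOH at rt and no stereocentre is touched.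

Step 11
Reactants: 19 1-bromodocosane, 7 methyl (2R)-oxirane-2-carboxylate
Product: 21 methyl (2R)-2-hydroxypentacosanoate, via docosylmagnesium bromide 20 (not isolated)
Conditions: 19, Mg, THF, 50 °C; then 7, CuI (10 mol%), THF, −30 to 0 °C; aq. NH4Cl
Reagents that add atoms: none
Why: Copper-catalysed epoxide opening by the Grignard reagent at C3 of the glycidate (C22 + C3 = C25 chain); C2 is not a reacting centre and stays R.

Step 12
Reactants: 21 methyl (2R)-2-hydroxypentacosanoate
Product: 22 (2R)-2-hydroxypentacosanoic acid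
Conditions: LiOH, THF/MeOH/H2O, 50 °C; then aq. HCl
Reagents that add atoms: lithium hydroxide, [Li+].[OH-]
Why: Ester saponification by acyl substitution; the α-hydroxy carboxylate does not epimerise under these mild conditions.

Step 13
Reactants: 18 (2S,3S,4R,6E)-2-amino-11-[(1S,2S)-2-butylcyclopropyl]undec-6-ene-1,3,4-triol, 22 (2R)-2-hydroxypentacosanoic acid
Product: 23 (2R)-N-[(2S,3S,4R,6E)-11-[(1S,2S)-2-butylcyclopropyl]-1,3,4-trihydroxyundec-6-en-2-yl]-2-hydroxypentacosanamide (CNP0280669.1)
Conditions: EDC·HCl, HOBt, Et3N, THF/CH2Cl2, rt to 40 °C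
Reagents that add atoms: none
Why: Carbodiimide/HOBt amide coupling, in which the primary amine is far more nucleophilic than the four free hydroxyl groups toward the benzotriazolyl ester; no stereocentre reacts and α-hydroxy active esters do not racemise.

**Compound list**
1 | (2E)-hept-2-en-1-ol | CCCC/C=C/CO | starting material
2 | [(1S,2S)-2-butylcyclopropyl]methanol | OC[C@H]1C[C@@H]1CCCC | intermediate
3 | (1S,2S)-1-(bromomethyl)-2-butylcyclopropane | BrC[C@H]1C[C@@H]1CCCC | intermediate
4 | 5-bromopent-1-ene | C=CCCCBr | starting material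
5 | pent-4-en-1-ylmagnesium bromide | C=CCCC[Mg]Br | intermediate (not isolated)
6 | (1S,2S)-1-butyl-2-(hex-5-en-1-yl)cyclopropane | C=CCCCC[C@H]1C[C@@H]1CCCC | intermediate
7 | methyl (2R)-oxirane-2-carboxylate | COC(=O)[C@H]1CO1 | starting material
8 | vinylmagnesium bromide | C=C[Mg]Br | starting material
9 | methyl (2R)-2-hydroxypent-4-enoate | COC(=O)[C@H](O)CC=C | intermediate
10 | methyl (2R)-2-[(tert-butyldimethylsilyl)oxy]pent-4-enoate | COC(=O)[C@H](O[Si](C)(C)C(C)(C)C)CC=C | intermediate
11 | methyl (2R,4E)-9-[(1S,2S)-2-butylcyclopropyl]-2-[(tert-butyldimethylsilyl)oxy]non-4-enoate | COC(=O)[C@H](O[Si](C)(C)C(C)(C)C)C/C=C/CCCC[C@H]1C[C@@H]1CCCC | intermediate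
12 | (2R,4E)-9-[(1S,2S)-2-butylcyclopropyl]-2-[(tert-butyldimethylsilyl)oxy]non-4-enal | O=C[C@H](O[Si](C)(C)C(C)(C)C)C/C=C/CCCC[C@H]1C[C@@H]1CCCC | intermediate
13 | [(tert-butyldimethylsilyl)oxy]acetaldehyde | O=CCO[Si](C)(C)C(C)(C)C | starting material
14 | (R)-2-methylpropane-2-sulfinamide | CC(C)(C)[S@@](=O)N | starting material
15 | (R)-N-[(E)-2-[(tert-butyldimethylsilyl)oxy]ethylidene]-2-methylpropane-2-sulfinamide | CC(C)(C)[S@@](=O)/N=C/CO[Si](C)(C)C(C)(C)C | intermediate
16 | diiodosamarium ketyl radical of 12 (O-bound trivalent samarium, radical at the former carbonyl carbon) | I[Sm](I)O[CH][C@H](O[Si](C)(C)C(C)(C)C)C/C=C/CCCC[C@H]1C[C@@H]1CCCC | intermediate (not isolated)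
17 | (R)-N-[(2S,3S,4R,6E)-11-[(1S,2S)-2-butylcyclopropyl]-1,4-bis[(tert-butyldimethylsilyl)oxy]-3-hydroxyundec-6-en-2-yl]-2-methylpropane-2-sulfinamide | CC(C)(C)[S@@](=O)N[C@@H](CO[Si](C)(C)C(C)(C)C)[C@H](O)[C@H](O[Si](C)(C)C(C)(C)C)C/C=C/CCCC[C@H]1C[C@@H]1CCCC | intermediate
18 | (2S,3S,4R,6E)-2-amino-11-[(1S,2S)-2-butylcyclopropyl]undec-6-ene-1,3,4-triol | N[C@@H](CO)[C@H](O)[C@H](O)C/C=C/CCCC[C@H]1C[C@@H]1CCCC | intermediate
19 | 1-bromodocosane | CCCCCCCCCCCCCCCCCCCCCCBr | starting material
20 | docosylmagnesium bromide | CCCCCCCCCCCCCCCCCCCCCC[Mg]Br | intermediate (not isolated)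
21 | methyl (2R)-2-hydroxypentacosanoate | CCCCCCCCCCCCCCCCCCCCCCC[C@@H](O)C(=O)OC | intermediate
22 | (2R)-2-hydroxypentacosanoic acid | CCCCCCCCCCCCCCCCCCCCCCC[C@@H](O)C(=O)O | intermediate
23 | (2R)-N-[(2S,3S,4R,6E)-11-[(1S,2S)-2-butylcyclopropyl]-1,3,4-trihydroxyundec-6-en-2-yl]-2-hydroxypentacosanamide | CCCCCCCCCCCCCCCCCCCCCCC[C@@H](O)C(=O)N[C@@H](CO)[C@H](O)[C@H](O)C/C=C/CCCC[C@H]1C[C@@H]1CCCC | target

**Step count**
Total: 13 steps. Longest linear sequence: 8 steps (1, 2, 3, 6, 7, 9, 10, 13).

**Three steps most likely to fail**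

Step 9 (key coupling). The ketyl of an α-silyloxy aldehyde may pinacol-dimerise, be reduced further with loss of the silyloxy group, or give imperfect double diastereocontrol. The sense at C2 is set by the auxiliary, reasoned here from the open transition-state model rather than confirmed on this substrate; the enantiomeric sulfinamide would correct it if it proved opposite. Fallback, setting out from aldehyde 12 and coming back at 18: the same C2–C3 bond is made by a nitroaldol reaction, the nitronate carbon serving as the nucleophilic α-amino carbon. 2-Nitroethanol is silylated (TBSCl, imidazole) to tert-butyldimethyl(2-nitroethoxy)silane F1. Addition of F1 to 12 with catalytic Bu4NF (THF, −20 °C) gives (2S,3S,4R,6E)-11-[(1S,2S)-2-butylcyclopropyl]-1,4-bis[(tert-butyldimethylsilyl)oxy]-2-nitroundec-6-en-3-ol F2; Felkin-type 3,4-anti addition is expected, the C2 epimers equilibrate through the nitronate, and the wanted isomer is separated. Zn/AcOH reduces the nitro group, leaving alkene and cyclopropane alone, to (2S,3S,4R,6E)-2-amino-11-[(1S,2S)-2-butylcyclopropyl]-1,4-bis[(tert-butyldimethylsilyl)oxy]undec-6-en-3-ol F3, and HCl/MeOH then gives 18.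

Step 6 (alkene geometry). Metathesis of two unhindered terminal alkenes gives roughly 15–20% Z isomer, and its removal may be incomplete. Fallback, setting out from alkene 6 and coming back at 11, with the geometry fixed by syn-hydrozirconation instead of by equilibrium. Br2 (CH2Cl2, −78 °C) gives (1S,2S)-1-butyl-2-(5,6-dibromohexyl)cyclopropane F4, and NaNH2 in liquid NH3 gives (1S,2S)-1-butyl-2-(hex-5-yn-1-yl)cyclopropane F5. Cp2Zr(H)Cl and then I2 give (1S,2S)-1-butyl-2-[(5E)-6-iodohex-5-en-1-yl]cyclopropane F6. t-BuLi (2 equiv, Et2O, −78 °C) gives [(1E)-6-[(1S,2S)-2-butylcyclopropyl]hex-1-en-1-yl]lithium F7, and MgBr2·OEt2 converts it into [(1E)-6-[(1S,2S)-2-butylcyclopropyl]hex-1-en-1-yl]magnesium bromide F8. With catalytic CuI, F8 opens methyl (R)-glycidate 7 at C3, as in step 4, to methyl (2R,4E)-9-[(1S,2S)-2-butylcyclopropyl]-2-hydroxynon-4-enoate F9, and TBSCl/imidazole gives 11 as the pure E isomer.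

Step 3 (coupling at the cyclopropylmethyl carbon). Any radical character at this carbon would open the ring, and bromide 3 can rearrange on standing. Fallback, setting out from bromide 3 and coming back at 6, using a purely ionic SN2 alkylation. 5-Bromopent-1-ene 4 and PhSO2Na (DMF) give (pent-4-en-1-ylsulfonyl)benzene F10, and n-BuLi (THF, −78 °C) gives [1-(phenylsulfonyl)pent-4-en-1-yl]lithium F11. F11 alkylates 3 to ({1-[(1R,2S)-2-butylcyclopropyl]hept-6-en-2-yl}sulfonyl)benzene F12, obtained as both epimers at the sulfonyl carbon; the ring is unchanged in space and only its CIP label changes. Reductive desulfonylation with Na(Hg)/Na2HPO4 in MeOH, where the transient radical or anion sits one carbon away from the ring, gives 6.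

**Further compounds**
F1 | step 9 | tert-butyldimethyl(2-nitroethoxy)silane | [O-][N+](=O)CCO[Si](C)(C)C(C)(C)C
F2 | step 9 | (2S,3S,4R,6E)-11-[(1S,2S)-2-butylcyclopropyl]-1,4-bis[(tert-butyldimethylsilyl)oxy]-2-nitroundec-6-en-3-ol | [O-][N+](=O)[C@@H](CO[Si](C)(C)C(C)(C)C)[C@H](O)[C@H](O[Si](C)(C)C(C)(C)C)C/C=C/CCCC[C@H]1C[C@@H]1CCCC
F3 | step 9 | (2S,3S,4R,6E)-2-amino-11-[(1S,2S)-2-butylcyclopropyl]-1,4-bis[(tert-butyldimethylsilyl)oxy]undec-6-en-3-ol | N[C@@H](CO[Si](C)(C)C(C)(C)C)[C@H](O)[C@H](O[Si](C)(C)C(C)(C)C)C/C=C/CCCC[C@H]1C[C@@H]1CCCC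
F4 | step 6 | (1S,2S)-1-butyl-2-(5,6-dibromohexyl)cyclopropane (both epimers at the CHBr carbon) | BrCC(Br)CCCC[C@H]1C[C@@H]1CCCC
F5 | step 6 | (1S,2S)-1-butyl-2-(hex-5-yn-1-yl)cyclopropane | C#CCCCC[C@H]1C[C@@H]1CCCC
F6 | step 6 | (1S,2S)-1-butyl-2-[(5E)-6-iodohex-5-en-1-yl]cyclopropane | I/C=C/CCCC[C@H]1C[C@@H]1CCCC
F7 | step 6 | [(1E)-6-[(1S,2S)-2-butylcyclopropyl]hex-1-en-1-yl]lithium | [Li]/C=C/CCCC[C@H]1C[C@@H]1CCCC
F8 | step 6 | [(1E)-6-[(1S,2S)-2-butylcyclopropyl]hex-1-en-1-yl]magnesium bromide | Br[Mg]/C=C/CCCC[C@H]1C[C@@H]1CCCC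
F9 | step 6 | methyl (2R,4E)-9-[(1S,2S)-2-butylcyclopropyl]-2-hydroxynon-4-enoate | COC(=O)[C@H](O)C/C=C/CCCC[C@H]1C[C@@H]1CCCC
F10 | step 3 | (pent-4-en-1-ylsulfonyl)benzene | C=CCCCS(=O)(=O)c1ccccc1
F11 | step 3 | [1-(phenylsulfonyl)pent-4-en-1-yl]lithium | [Li]C(CCC=C)S(=O)(=O)c1ccccc1
F12 | step 3 | ({1-[(1R,2S)-2-butylcyclopropyl]hept-6-en-2-yl}sulfonyl)benzene (both epimers at the sulfonyl carbon) | C=CCCC(C[C@H]1C[C@@H]1CCCC)S(=O)(=O)c1ccccc1
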